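**Strategy.** The ester is made last. The C20 alcohol is cut between the two side-chain methylenes next to the ring, giving an (S)-α-cyclogeranyl Grignard reagent and 8-bromogeranyl acetate. The ring (C1 stereocentre, C2(Me)=C3, C4H2, C5H2, C6Me2) is closed between C5 and C6. The key step exploits the quaternary gem-dimethyl carbon C6 lying between C1 and C5: iron-hydride hydrogen-atom transfer to an isopropenyl group on C1 gives the tertiary C6 radical, which adds 6-endo to a vinyl ketone. One operation forms the ring and the quaternary carbon. The precursor is an acyclic 1,6-dien-3-one whose C1 configuration comes from a rhodium-catalysed asymmetric conjugate addition; the C3 ketone later becomes the C2=C3 alkene.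

Key step: step 4

Assumption: (R)-BINAP is taken as the ligand antipode that gives the 4R lactone 3, by analogy with the facial sense known for cyclic enones and enoates; if the sense is opposite, (S)-BINAP is used.

**Step 1**
Reactants: 1 furan-2(5H)-one; 2 4,4,5,5-tetramethyl-2-(prop-1-en-2-yl)-1,3,2-dioxaborolane (isopropenylboronic acid pinacol ester)
Product: 3 (4R)-4-(prop-1-en-2-yl)oxolan-2-one
Conditions: [Rh(cod)Cl]2 (2.5 mol %), (R)-BINAP (6 mol %), aq KOH (cat.), dioxane/H2O 10:1, 50 °C
Reagents that add atoms: none
Why: Hayashi–Miyaura asymmetric conjugate addition of an alkenylboron reagent to a cyclic enoate; the BINAP–rhodium alkenyl species adds to one face of the butenolide and so sets C4 (the future ring C1) as R.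

**Step 2**
Reactants: 3 (4R)-4-(prop-1-en-2-yl)oxolan-2-one
Product: 4 (3S,4R)-3-methyl-4-(prop-1-en-2-yl)oxolan-2-one
Conditions: LDA, THF, −78 °C; MeI, −78 → −40 °C
Reagents that add atoms: iodomethane, CI
Why: Lactone enolate alkylation in which methyl iodide should enter anti to the C4 isopropenyl group (trans product); this new centre is of no consequence because it becomes sp2 in step 6.

**Step 3**
Reactants: 4 (3S,4R)-3-methyl-4-(prop-1-en-2-yl)oxolan-2-one
Product: 5 (4S,5R)-5-(hydroxymethyl)-4,6-dimethylhepta-1,6-dien-3-one
Conditions: vinylmagnesium bromide (1.1 equiv), THF, −78 °C; pH 7 buffer quench at −78 °C; used directly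
Reagents that add atoms: vinylmagnesium bromide, C=C[Mg]Br
Why: Single Grignard addition to a lactone, in which the magnesium hemiketal alkoxide should persist at −78 °C and release the γ-hydroxy vinyl ketone only on quench, so that a second addition is avoided.

**Step 4**
Reactants: 5 (4S,5R)-5-(hydroxymethyl)-4,6-dimethylhepta-1,6-dien-3-one
Product: 6 (2S,3R)-3-(hydroxymethyl)-2,4,4-trimethylcyclohexan-1-one
Conditions: Fe(acac)3 (30 mol %), PhSiH3 (2.5 equiv), degassed EtOH/ethylene glycol 5:1, 0.02 M, 60 °C
Reagents that add atoms: none
Why: An iron hydride formed from Fe(acac)3 and PhSiH3 in ethanol transfers a hydrogen atom to the CH2 terminus of the electron-rich isopropenyl group (Markovnikov), the tertiary radical adds to the terminal carbon of the vinyl ketone, and the α-keto radical is reduced to the enolate and protonated by the solvent. The closest known reaction type is the hydrogen-atom-transfer-initiated Giese reaction (reductive coupling of an unactivated alkene with an enone), here in its intramolecular form. The six-membered ring closes in the 6-endo-trig mode, as expected for a 4-oxohex-5-enyl radical, because the carbonyl inside the chain and the polarity match (nucleophilic tertiary radical, enone β-carbon) disfavour 5-exo attack at the α-carbon. No lasting stereocentre is created, since the new quaternary carbon carries two methyl groups and the pre-set centre next to the radical is not touched. The step needs hydrogen-atom transfer to the 1,1-disubstituted alkene in preference to the enone, and ring closure faster than reduction of the radical or return of a β-hydrogen from the stereocentre to the metal; the hydridic iron hydride, the dilution and the fast intramolecular trap should secure this.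

**Step 5**
Reactants: 6 (2S,3R)-3-(hydroxymethyl)-2,4,4-trimethylcyclohexan-1-one
Product: 7 (2S,3R)-3-(bromomethyl)-2,4,4-trimethylcyclohexan-1-one
Conditions: CBr4, PPh3, CH2Cl2, 0 °C
Reagents that add atoms: carbon tetrabromide, BrC(Br)(Br)Br
Why: Appel reaction of the primary alcohol by SN2 displacement of the alkoxyphosphonium ion, which leaves the ketone and the ring stereocentre untouched.

**Step 6**
Reactants: 7 (2S,3R)-3-(bromomethyl)-2,4,4-trimethylcyclohexan-1-one
Product: 8 (3S)-3-(bromomethyl)-2,4,4-trimethylcyclohex-1-en-1-yl trifluoromethanesulfonate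
Conditions: Tf2O, 2,6-di-tert-butyl-4-methylpyridine, CH2Cl2, 0 → 23 °C; regioisomeric triflate removed by chromatography
Reagents that add atoms: trifluoromethanesulfonic anhydride, O=S(=O)(OS(=O)(=O)C(F)(F)F)C(F)(F)F
Why: Enol triflate formation under amine-buffered, equilibrating conditions should favour the more substituted enol triflate toward the methyl-bearing carbon, which erases the C2 centre; no enolate is formed, so the γ-bromide cannot be displaced intramolecularly.

**Step 7**
Reactants: 8 (3S)-3-(bromomethyl)-2,4,4-trimethylcyclohex-1-en-1-yl trifluoromethanesulfonate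
Product: 9 (6S)-6-(bromomethyl)-1,5,5-trimethylcyclohex-1-ene ((S)-α-cyclogeranyl bromide)
Conditions: Pd(OAc)2 (5 mol %), PPh3 (10 mol %), Bu3N, HCO2H, DMF, 60 °C
Reagents that add atoms: none
Why: Palladium-catalysed formate reduction of the enol triflate (oxidative addition, formate exchange, decarboxylation, C–H reductive elimination) should leave the trisubstituted alkene in place, and the unactivated primary alkyl bromide is inert to the zerovalent palladium–triphenylphosphine catalyst.

**Step 8**
Reactants: 10 geranyl acetate ((2E)-3,7-dimethylocta-2,6-dien-1-yl acetate)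
Product: 11 (2E,6E)-8-hydroxy-3,7-dimethylocta-2,6-dien-1-yl acetate
Conditions: SeO2 (10 mol %), t-BuOOH, salicylic acid (10 mol %), CH2Cl2, 23 °C
Reagents that add atoms: tert-butyl hydroperoxide, CC(C)(C)OO
Why: Riley allylic oxidation (ene reaction, then [2,3]-shift) should be selective for the E methyl group of the electron-rich terminal alkene, the alkene next to the acetate being deactivated.

**Step 9**
Reactants: 11 (2E,6E)-8-hydroxy-3,7-dimethylocta-2,6-dien-1-yl acetate
Product: 12 (2E,6E)-8-bromo-3,7-dimethylocta-2,6-dien-1-yl acetate
Conditions: CBr4, PPh3, CH2Cl2, 0 °C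
Reagents that add atoms: carbon tetrabromide, BrC(Br)(Br)Br
Why: Appel reaction of the primary allylic alcohol at low temperature should give the allylic bromide without allylic transposition or loss of the E geometry.

**Step 10**
Reactants: 9 (6S)-6-(bromomethyl)-1,5,5-trimethylcyclohex-1-ene; 12 (2E,6E)-8-bromo-3,7-dimethylocta-2,6-dien-1-yl acetate
Product: 15 (2E,6E)-3,7-dimethyl-9-[(1S)-2,6,6-trimethylcyclohex-2-en-1-yl]nona-2,6-dien-1-ol, via cyclogeranylmagnesium bromide 13 (not isolated), via diterpenyl acetate 14 (not isolated)
Conditions: 9, Mg, THF, 40 °C; added to 12, Li2CuCl4 (5 mol %), THF, −78 → −20 °C; then MeOH, K2CO3, 23 °C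
Reagents that add atoms: none
Why: Copper-catalysed cross-coupling of a primary alkyl Grignard reagent with a primary allylic bromide should proceed by direct (α) substitution with retention of the E alkene and much faster than attack on the acetate at −78 °C; methanolysis in the same flask then frees the allylic alcohol.

**Step 11**
Reactants: 15 (2E,6E)-3,7-dimethyl-9-[(1S)-2,6,6-trimethylcyclohex-2-en-1-yl]nona-2,6-dien-1-ol; 16 α-linolenic acid ((9Z,12Z,15Z)-octadeca-9,12,15-trienoic acid)
Product: 17 (2E,6E)-3,7-dimethyl-9-[(1S)-2,6,6-trimethylcyclohex-2-en-1-yl]nona-2,6-dien-1-yl (9Z,12Z,15Z)-octadeca-9,12,15-trienoate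
Conditions: DCC, DMAP (10 mol %), CH2Cl2, 0 → 23 °C, argon, dark
Reagents that add atoms: none
Why: Steglich esterification of the primary allylic alcohol under neutral conditions should keep the skipped all-Z triene, both E alkenes and the ring stereocentre intact.

**Compound list**
1 | furan-2(5H)-one | O=C1OCC=C1 | starting material
2 | 4,4,5,5-tetramethyl-2-(prop-1-en-2-yl)-1,3,2-dioxaborolane | CC(=C)B1OC(C)(C)C(C)(C)O1 | starting material
3 | (4R)-4-(prop-1-en-2-yl)oxolan-2-one | CC(=C)[C@@H]1COC(=O)C1 | intermediate
4 | (3S,4R)-3-methyl-4-(prop-1-en-2-yl)oxolan-2-one (trans) | CC(=C)[C@@H]1COC(=O)[C@H]1C | intermediate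
5 | (4S,5R)-5-(hydroxymethyl)-4,6-dimethylhepta-1,6-dien-3-one | CC(=C)[C@@H]([C@H](C)C(=O)C=C)CO | intermediate
6 | (2S,3R)-3-(hydroxymethyl)-2,4,4-trimethylcyclohexan-1-one (C2 epimerisable, erased in step 6) | CC1(C)CCC(=O)[C@@H](C)[C@H]1CO | intermediate
7 | (2S,3R)-3-(bromomethyl)-2,4,4-trimethylcyclohexan-1-one | CC1(C)CCC(=O)[C@@H](C)[C@H]1CBr | intermediate
8 | (3S)-3-(bromomethyl)-2,4,4-trimethylcyclohex-1-en-1-yl trifluoromethanesulfonate | CC1=C(OS(=O)(=O)C(F)(F)F)CCC(C)(C)[C@@H]1CBr | intermediate
9 | (6S)-6-(bromomethyl)-1,5,5-trimethylcyclohex-1-ene | CC1=CCCC(C)(C)[C@@H]1CBr | intermediate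
10 | geranyl acetate | CC(C)=CCC/C(C)=C/COC(C)=O | starting material
11 | (2E,6E)-8-hydroxy-3,7-dimethylocta-2,6-dien-1-yl acetate | OC/C(C)=C/CC/C(C)=C/COC(C)=O | intermediate
12 | (2E,6E)-8-bromo-3,7-dimethylocta-2,6-dien-1-yl acetate | BrC/C(C)=C/CC/C(C)=C/COC(C)=O | intermediate
13 | {[(1S)-2,6,6-trimethylcyclohex-2-en-1-yl]methyl}magnesium bromide | CC1=CCCC(C)(C)[C@@H]1C[Mg]Br | intermediate
14 | (2E,6E)-3,7-dimethyl-9-[(1S)-2,6,6-trimethylcyclohex-2-en-1-yl]nona-2,6-dien-1-yl acetate | CC(=O)OC/C=C(\C)CC/C=C(\C)CC[C@@H]1C(C)=CCCC1(C)C | intermediate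
15 | (2E,6E)-3,7-dimethyl-9-[(1S)-2,6,6-trimethylcyclohex-2-en-1-yl]nona-2,6-dien-1-ol | OC/C=C(\C)CC/C=C(\C)CC[C@@H]1C(C)=CCCC1(C)C | intermediate
16 | α-linolenic acid | CC/C=C\C/C=C\C/C=C\CCCCCCCC(=O)O | starting material
17 | (2E,6E)-3,7-dimethyl-9-[(1S)-2,6,6-trimethylcyclohex-2-en-1-yl]nona-2,6-dien-1-yl (9Z,12Z,15Z)-octadeca-9,12,15-trienoate | CC/C=C\C/C=C\C/C=C\CCCCCCCC(=O)OC/C=C(\C)CC/C=C(\C)CC[C@@H]1C(C)=CCCC1(C)C | target

**Totals.** Total steps: 11. Longest linear sequence: 9 steps (steps 1 to 7, then 10 and 11); the side-chain branch is steps 8 and 9.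

**Steps most likely to fail**

Step 4. The tertiary radical may be reduced before it cyclises (also if part of 5 rests as its cyclic hemiketal), the vinyl ketone may be reduced or oligomerise, or reversible hydrogen-atom transfer may move the alkene toward the stereocentre and erode its configuration. The fallback sets out from 4 and returns at 6, making the same radical by halogen abstraction instead of hydrogen-atom transfer. Markovnikov addition of HBr (HBr in AcOH, CH2Cl2, 0 °C) to the isopropenyl group should give (3S,4S)-4-(2-bromopropan-2-yl)-3-methyloxolan-2-one F1. Vinylmagnesium bromide at −78 °C, as in step 3, should then give (4S,5S)-6-bromo-5-(hydroxymethyl)-4,6-dimethylhept-1-en-3-one F2. Slow addition of Bu3SnH with Et3B and air (toluene, 0 °C) abstracts the tertiary bromine, and the radical closes 6-endo onto the vinyl ketone to give 6 (tin hydride Giese cyclisation).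

Step 6. Enolisation may be poorly regioselective, so that part of the triflate forms toward the ring CH2 and the alkene ends up in the wrong position. The fallback sets out from 7 and returns at 9. Reduction with lithium tri-sec-butylborohydride (THF, −78 °C) should deliver hydride equatorially and give the axial alcohol (1R,2S,3R)-3-(bromomethyl)-2,4,4-trimethylcyclohexan-1-ol F3. Anti elimination with POCl3 in pyridine, in which the axial C2–H is antiperiplanar to the axial oxygen and the Zaitsev orientation is preferred, gives 9.

Step 3. The Grignard reagent may add a second time if the ketone is released early, and the hydroxy vinyl ketone may be lost by conjugate addition or oligomerisation during work-up. The fallback sets out from 4 and returns at 5. Aminolysis of the lactone with N,O-dimethylhydroxylamine hydrochloride and AlMe3 (CH2Cl2, 0 °C) gives the Weinreb amide (2S,3R)-3-(hydroxymethyl)-N-methoxy-N,2,4-trimethylpent-4-enamide F4. Its chelated adduct with vinylmagnesium bromide (2.5 equiv, THF, 0 °C, inverse quench into cold aqueous acid) cannot add a second time and gives 5.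

**Further compounds**
F1 | step 4 | (3S,4S)-4-(2-bromopropan-2-yl)-3-methyloxolan-2-one | CC(C)(Br)[C@@H]1COC(=O)[C@H]1C
F2 | step 4 | (4S,5S)-6-bromo-5-(hydroxymethyl)-4,6-dimethylhept-1-en-3-one | CC(C)(Br)[C@@H]([C@H](C)C(=O)C=C)CO
F3 | step 6 | (1R,2S,3R)-3-(bromomethyl)-2,4,4-trimethylcyclohexan-1-ol | CC1(C)CC[C@@H](O)[C@@H](C)[C@H]1CBr
F4 | step 3 | (2S,3R)-3-(hydroxymethyl)-N-methoxy-N,2,4-trimethylpent-4-enamide | CC(=C)[C@@H]([C@H](C)C(=O)N(C)OC)CO
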